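The route rests on disconnecting the C5–C6 bond of ring A, the tetrahydrofuran (O, C3, C4, C5, C6; C1 is the lactone carbonyl of ring B). C6 is quaternary and its methyl and methylene branches are too alike for a face-selective addition, so it is carried as a secondary ether carbon of defined (S) configuration whose C6–H bond, activated by the ring oxygen, is exchanged for carbon. A dirhodium carbene generated at C5 of diazoketone 18 inserts into that bond with retention, closing ring A as furanone 20 and creating the quaternary centre in one operation. The precursor is an acyclic alpha-alkoxy diazoketone: an (S)-alkan-2-yl ether of a C3 carbinol carrying the CH2CO2Me arm.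

Key step: step 8

Remark: the target is S at C3, C4 and C6 and needs nine chain carbons beyond C6 before olefination; reactive intermediates are drawn as monomers and the dirhodium core of carbene 19 is abbreviated to one Rh atom.
Numbering: C1 lactone carbonyl, C2, C3 (ring-fusion CH), C4 (ring-fusion C–CH3), C5, C6 (quaternary), C7–C18 side chain. TBS = tert-butyldimethylsilyl.

Step 1
Reactants: 1 8-bromooctan-1-ol
Product: 2 (8-bromooctyloxy)(tert-butyl)dimethylsilane
Conditions: TBSCl, imidazole, CH2Cl2, 0 °C → rt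
Reagents that add atoms: tert-butyldimethylsilyl chloride CC(C)(C)[Si](C)(C)Cl
Why: Silyl ether protection of a primary alcohol is routine and masks the hydroxyl so that the bromide can be turned into a Grignard reagent.

Step 2
Reactants: 2 (8-bromooctyloxy)(tert-butyl)dimethylsilane; 3 (S)-propylene oxide
Product: 5 (S)-11-(TBS-oxy)undecan-2-ol, via Grignard reagent 4 (not isolated)
Conditions: Mg, THF, 45 °C; then CuI (5 mol%), 3, −30 → 0 °C; H2O/aq. NH4Cl
Reagents that add atoms: none
Why: Copper-catalysed Grignard opening of a terminal epoxide is an SN2 attack at the unsubstituted CH2 carbon, so the oxygen-bearing stereocentre of 3 is not involved and becomes the (S)-carbinol carbon, the future C6.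

Step 3
Reactants: 5 (S)-11-(TBS-oxy)undecan-2-ol; 6 bromoacetic acid
Product: 8 2-{[(S)-11-(TBS-oxy)undecan-2-yl]oxy}acetic acid, via sodium alkoxide 7 (not isolated)
Conditions: NaH (3 equiv), THF, 0 °C → rt; then 6, Bu4NI (cat.), rt → 45 °C; cold aq. citric acid to pH 4
Reagents that add atoms: none
Why: Williamson ether synthesis between the secondary alkoxide and sodium bromoacetate is an SN2 displacement at a primary carbon, so the C6–O bond is never broken and the (S) configuration is kept.

Step 4
Reactants: 8 2-{[(S)-11-(TBS-oxy)undecan-2-yl]oxy}acetic acid; 9 (R)-4-benzyloxazolidin-2-one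
Product: 11 (R)-4-benzyl-3-(2-{[(S)-11-(TBS-oxy)undecan-2-yl]oxy}acetyl)oxazolidin-2-one, via mixed pivalic anhydride 10 (not isolated)
Conditions: PivCl, Et3N, THF, −20 °C; then LiCl, 9, −20 °C → rt
Reagents that add atoms: none
Why: N-acylation of an oxazolidinone through a pivaloyl mixed anhydride (attachment of an Evans auxiliary) is reliable because the nucleophile attacks the unhindered glycolyl carbonyl and not the carbonyl shielded by tert-butyl.

Step 5
Reactants: 11 (R)-4-benzyl-3-(2-{[(S)-11-(TBS-oxy)undecan-2-yl]oxy}acetyl)oxazolidin-2-one; 12 methyl bromoacetate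
Product: 14 methyl (S)-4-[(R)-4-benzyl-2-oxooxazolidin-3-yl]-4-oxo-3-{[(S)-11-(TBS-oxy)undecan-2-yl]oxy}butanoate, via sodium enolate 13 (not isolated)
Conditions: NaHMDS, THF, −78 °C; then 12, −78 → −45 °C; aq. NH4Cl at −45 °C
Reagents that add atoms: none
Why: Evans alkylation of a glycolate imide goes through the sodium-chelated Z-enolate, which the reactive alpha-bromo ester attacks on the face opposite the benzyl group of the (R)-auxiliary, and this sets C3 as S.

Step 6
Reactants: 14 methyl (S)-4-[(R)-4-benzyl-2-oxooxazolidin-3-yl]-4-oxo-3-{[(S)-11-(TBS-oxy)undecan-2-yl]oxy}butanoate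
Product: 16 (S)-4-methoxy-4-oxo-2-{[(S)-11-(TBS-oxy)undecan-2-yl]oxy}butanoic acid, via peroxy acid 15 (not isolated)
Conditions: LiOH, H2O2, THF/H2O (3:1), 0 °C; aq. Na2SO3; 1 M HCl to pH 3–4 at 0 °C
Reagents that add atoms: hydrogen peroxide OO
Why: Hydroperoxide cleavage of an N-acyl oxazolidinone is selective for the exocyclic imide carbonyl, and at 0 °C with excess peroxide buffering the hydroxide the methyl ester, the silyl ether and the C3 stereocentre should survive.

Step 7
Reactants: 16 (S)-4-methoxy-4-oxo-2-{[(S)-11-(TBS-oxy)undecan-2-yl]oxy}butanoic acid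
Product: 18 methyl (S)-5-diazo-4-oxo-3-{[(S)-11-(TBS-oxy)undecan-2-yl]oxy}pentanoate, via mixed carbonic anhydride 17 (not isolated)
Conditions: iBuOCOCl, Et3N, THF, −15 °C; filter; then CH2N2, Et2O, 0 °C → rt
Reagents that add atoms: diazomethane C=[N+]=[N-]
Why: Acylation of diazomethane by a mixed carbonic anhydride (first stage of the Arndt–Eistert sequence) occurs at the more electrophilic alpha-alkoxy acyl carbonyl under non-acidic conditions, so neither the silyl ether nor the C3 configuration is at risk.

Step 8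
Reactants: 18 methyl (S)-5-diazo-4-oxo-3-{[(S)-11-(TBS-oxy)undecan-2-yl]oxy}pentanoate
Product: 20 methyl 2-[(2S,5S)-5-methyl-3-oxo-5-(9-(TBS-oxy)nonyl)tetrahydrofuran-2-yl]acetate, via rhodium carbene 19 (not isolated)
Conditions: Rh2(OAc)4 (2 mol%), CH2Cl2, rt, slow addition of 18 (final 0.01 M)
Reagents that add atoms: none
Why: Dirhodium tetraacetate, a dimer of divalent rhodium, decomposes the diazo group with loss of N2 to give the electrophilic carbene 19 at C5, which attacks the C6–H bond through a three-centre transition state in which hydrogen shift to C5 and C5–C6 bond formation are concerted. The closest known reaction type is the dirhodium-catalysed intramolecular 1,5 C–H insertion of alpha-alkoxy diazoketones to 3(2H)-furanones, together with the established retention of configuration when such carbenes insert into tertiary C–H stereocentres. Ring A closes by C–C bond formation between the carbene carbon C5 and the ether carbon C6 across the C4–C3–O tether, a 1,5 insertion that gives a five-membered ring. The new quaternary stereocentre C6 is controlled only by the (S)-carbinol carbon made in step 2, because the incoming C5 takes the position of the departing hydrogen, while C3 is a bystander under these neutral conditions. The step needs site selectivity and retention: C6–H is the only C–H bond whose insertion closes a five-membered ring and it is both tertiary and activated by the adjacent oxygen, whereas C6–CH3 or C7–H would need a six-membered ring, attack on the ether oxygen would need a four-membered ylide, and the ester carbonyl is a poor carbene acceptor. Slow addition at high dilution suppresses carbene dimerisation, and the remote silyl ether is inert.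

Step 9
Reactants: 20 methyl 2-[(2S,5S)-5-methyl-3-oxo-5-(9-(TBS-oxy)nonyl)tetrahydrofuran-2-yl]acetate
Product: 22 (1S,5S,7S)-1,7-dimethyl-7-(9-(TBS-oxy)nonyl)-2,6-dioxabicyclo[3.3.0]octan-3-one, via hydroxy ester 21 (not isolated)
Conditions: MeTi(OiPr)3 (from ClTi(OiPr)3 + MeLi, Et2O, −40 °C), then 20, −40 °C → rt; aq. NH4Cl; PPTS (cat.), CH2Cl2, rt
Reagents that add atoms: methyltitanium triisopropoxide C[Ti](OC(C)C)(OC(C)C)OC(C)C
Why: Carbonyl addition of a non-basic organotitanium reagent is chemoselective for the ketone over the ester and avoids enolisation, the methyl group should enter C4 on the face anti to the C3 CH2CO2Me arm so that C4 becomes S with its oxygen cis to that arm, and this cis hydroxy ester closes ring B by lactonisation whereas a trans isomer cannot.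

Step 10
Reactants: 22 (1S,5S,7S)-1,7-dimethyl-7-(9-(TBS-oxy)nonyl)-2,6-dioxabicyclo[3.3.0]octan-3-one
Product: 23 (1S,5S,7S)-7-(9-hydroxynonyl)-1,7-dimethyl-2,6-dioxabicyclo[3.3.0]octan-3-one
Conditions: HF·pyridine, THF, 0 °C → rt
Reagents that add atoms: none
Why: Fluoride-mediated cleavage of a primary silyl ether under mildly acidic conditions is routine and leaves the lactone and both tertiary ether carbons untouched.

Step 11
Reactants: 23 (1S,5S,7S)-7-(9-hydroxynonyl)-1,7-dimethyl-2,6-dioxabicyclo[3.3.0]octan-3-one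
Product: 24 9-[(1S,5S,7S)-1,7-dimethyl-3-oxo-2,6-dioxabicyclo[3.3.0]octan-7-yl]nonanal
Conditions: TEMPO (10 mol%), PhI(OAc)2, CH2Cl2, rt
Reagents that add atoms: none
Why: Nitroxyl-catalysed oxidation with a hypervalent iodine co-oxidant converts a primary alcohol into the aldehyde without over-oxidation and without base, so the lactone is not endangered.

Step 12
Reactants: 24 9-[(1S,5S,7S)-1,7-dimethyl-3-oxo-2,6-dioxabicyclo[3.3.0]octan-7-yl]nonanal; 25 diethyl cinnamylphosphonate
Product: 27 plakortone P, via lithiated phosphonate 26 (not isolated)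
Conditions: 25 (1.3 equiv), LiHMDS (1.2 equiv), THF, −78 °C; then 24, −78 °C → rt
Reagents that add atoms: none
Why: Horner–Wadsworth–Emmons olefination with the stabilised allylic phosphonate anion should form the C15=C16 double bond with E geometry because addition to the aldehyde is reversible and the more stable adduct collapses to the trans alkene, the cinnamyl C17=C18 bond keeps its E geometry, and the phosphonate is held in excess over base so that the lactone meets no free amide.

Compound list
1 | 8-bromooctan-1-ol | OCCCCCCCCBr | starting material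
2 | (8-bromooctyloxy)(tert-butyl)dimethylsilane | BrCCCCCCCCO[Si](C)(C)C(C)(C)C | intermediate
3 | (S)-propylene oxide | C[C@H]1CO1 | starting material
4 | [8-(TBS-oxy)octyl]magnesium bromide (Grignard reagent, formed in the flask) | Br[Mg]CCCCCCCCO[Si](C)(C)C(C)(C)C | intermediate
5 | (S)-11-(TBS-oxy)undecan-2-ol | C[C@H](O)CCCCCCCCCO[Si](C)(C)C(C)(C)C | intermediate
6 | bromoacetic acid | OC(=O)CBr | starting material
7 | sodium alkoxide of 5 (formed in the flask) | C[C@H]([O-])CCCCCCCCCO[Si](C)(C)C(C)(C)C.[Na+] | intermediate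
8 | 2-{[(S)-11-(TBS-oxy)undecan-2-yl]oxy}acetic acid | C[C@H](OCC(=O)O)CCCCCCCCCO[Si](C)(C)C(C)(C)C | intermediate
9 | (R)-4-benzyloxazolidin-2-one | O=C1N[C@H](Cc2ccccc2)CO1 | starting material
10 | mixed anhydride of 8 with pivalic acid (formed in the flask) | C[C@H](OCC(=O)OC(=O)C(C)(C)C)CCCCCCCCCO[Si](C)(C)C(C)(C)C | intermediate
11 | (R)-4-benzyl-3-(2-{[(S)-11-(TBS-oxy)undecan-2-yl]oxy}acetyl)oxazolidin-2-one | C[C@H](OCC(=O)N1[C@H](Cc2ccccc2)COC1=O)CCCCCCCCCO[Si](C)(C)C(C)(C)C | intermediate
12 | methyl bromoacetate | COC(=O)CBr | starting material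
13 | sodium (Z)-enolate of 11 (formed in the flask) | C[C@H](O/C=C(\[O-])N1[C@H](Cc2ccccc2)COC1=O)CCCCCCCCCO[Si](C)(C)C(C)(C)C.[Na+] | intermediate
14 | methyl (S)-4-[(R)-4-benzyl-2-oxooxazolidin-3-yl]-4-oxo-3-{[(S)-11-(TBS-oxy)undecan-2-yl]oxy}butanoate | COC(=O)C[C@H](O[C@@H](C)CCCCCCCCCO[Si](C)(C)C(C)(C)C)C(=O)N1[C@H](Cc2ccccc2)COC1=O | intermediate
15 | peroxy acid corresponding to 16 (formed in the flask) | COC(=O)C[C@H](O[C@@H](C)CCCCCCCCCO[Si](C)(C)C(C)(C)C)C(=O)OO | intermediate
16 | (S)-4-methoxy-4-oxo-2-{[(S)-11-(TBS-oxy)undecan-2-yl]oxy}butanoic acid | COC(=O)C[C@H](O[C@@H](C)CCCCCCCCCO[Si](C)(C)C(C)(C)C)C(=O)O | intermediate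
17 | isobutyl carbonic mixed anhydride of 16 (formed in the flask) | COC(=O)C[C@H](O[C@@H](C)CCCCCCCCCO[Si](C)(C)C(C)(C)C)C(=O)OC(=O)OCC(C)C | intermediate
18 | methyl (S)-5-diazo-4-oxo-3-{[(S)-11-(TBS-oxy)undecan-2-yl]oxy}pentanoate | COC(=O)C[C@H](O[C@@H](C)CCCCCCCCCO[Si](C)(C)C(C)(C)C)C(=O)C=[N+]=[N-] | intermediate
19 | rhodium carbene at C5 derived from 18 (formed in the flask; dirhodium core abbreviated) | COC(=O)C[C@H](O[C@@H](C)CCCCCCCCCO[Si](C)(C)C(C)(C)C)C(=O)C=[Rh] | intermediate
20 | methyl 2-[(2S,5S)-5-methyl-3-oxo-5-(9-(TBS-oxy)nonyl)tetrahydrofuran-2-yl]acetate | C[C@]1(CCCCCCCCCO[Si](C)(C)C(C)(C)C)CC(=O)[C@H](CC(=O)OC)O1 | intermediate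
21 | methyl 2-[(2S,3S,5S)-3-hydroxy-3,5-dimethyl-5-(9-(TBS-oxy)nonyl)tetrahydrofuran-2-yl]acetate (formed in the flask) | C[C@]1(CCCCCCCCCO[Si](C)(C)C(C)(C)C)C[C@](C)(O)[C@H](CC(=O)OC)O1 | intermediate
22 | (1S,5S,7S)-1,7-dimethyl-7-(9-(TBS-oxy)nonyl)-2,6-dioxabicyclo[3.3.0]octan-3-one | C[C@]1(CCCCCCCCCO[Si](C)(C)C(C)(C)C)C[C@]2(C)OC(=O)C[C@@H]2O1 | intermediate
23 | (1S,5S,7S)-7-(9-hydroxynonyl)-1,7-dimethyl-2,6-dioxabicyclo[3.3.0]octan-3-one | C[C@]1(CCCCCCCCCO)C[C@]2(C)OC(=O)C[C@@H]2O1 | intermediate
24 | 9-[(1S,5S,7S)-1,7-dimethyl-3-oxo-2,6-dioxabicyclo[3.3.0]octan-7-yl]nonanal | C[C@]1(CCCCCCCCC=O)C[C@]2(C)OC(=O)C[C@@H]2O1 | intermediate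
25 | diethyl cinnamylphosphonate, diethyl (E)-(3-phenylprop-2-en-1-yl)phosphonate | CCOP(=O)(C/C=C/c1ccccc1)OCC | starting material
26 | alpha-lithiated 25 (formed in the flask) | CCOP(=O)([CH-]/C=C/c1ccccc1)OCC.[Li+] | intermediate
27 | plakortone P, (1S,5S,7S)-1,7-dimethyl-7-[(9E,11E)-12-phenyldodeca-9,11-dien-1-yl]-2,6-dioxabicyclo[3.3.0]octan-3-one | C[C@]1(CCCCCCCC/C=C/C=C/c2ccccc2)C[C@]2(C)OC(=O)C[C@@H]2O1 | target

Total step count: 12. Longest linear sequence: 12 steps (1 to 27; compounds 3, 6, 9, 12 and 25 are purchased).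

Steps most likely to fail

Risk 1 (step 8): the carbene may abstract hydride from C6 and collapse through oxygen instead of carbon, be trapped by the ester carbonyl, or insert stepwise with erosion of configuration at C6. The fallback sets out from acid 16 and comes back at silyl lactone 22, replacing steps 7 to 9. Acid 16 is coupled with N,O-dimethylhydroxylamine (EDC·HCl, N-methylmorpholine, CH2Cl2) to the Weinreb amide F1, which MeMgBr (THF, −78 → −20 °C) should convert into the methyl ketone F2. Lithiated trimethylsilyldiazomethane (TMSCHN2, n-BuLi, THF, −78 → 0 °C) turns the ketone into an alkylidene carbene. Its 1,5 C–H insertion into C6–H, a reaction type known to proceed with retention, should give the dihydrofuran ester F3 with the C4 methyl group already in place. Saponification (LiOH, THF/H2O, 0 °C) gives the dihydrofuran acid F4. Iodolactonisation (I2, NaHCO3, MeCN, 0 °C) lets the carboxylate reach C4 only from the face of its own tether and gives the iodolactone F5. Radical deiodination (Bu3SnH, AIBN, toluene, 80 °C) gives 22.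

Risk 2 (step 9): facial selectivity of methyl delivery may be poor because both faces of ring A carry a C6 substituent, and any basic behaviour of the reagent would enolise the ketone, leading to epimerisation at C3 or ring opening by beta-elimination. The fallback sets out from furanone 20 and comes back at silyl lactone 22. Non-basic methylenation of the ketone (Zn, CH2Br2, TiCl4, THF/CH2Cl2) gives the exocyclic alkene F6, and saponification (LiOH, THF/H2O, 0 °C) gives the alkene acid F7. Iodolactonisation (I2, NaHCO3, MeCN) closes ring B on the tertiary carbon C4 from the face of the tether, so C4 is set by the ring fusion and not by reagent approach, and gives the iodomethyl lactone F8. Reduction of the C–I bond (Bu3SnH, AIBN, toluene, 80 °C) turns CH2I into the C4 methyl group and gives 22.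

Risk 3 (step 5): the enolate of the hindered glycolate imide may decompose before it is alkylated or react with insufficient face selectivity, and the product could lose its alkoxide by beta-elimination if base is left. The fallback sets out from alcohol 5 and comes back at acid 16, replacing steps 3 to 6 with chiral-pool chemistry. Commercial dimethyl (R)-malate (COC(=O)C[C@@H](O)C(=O)OC) is converted into the malate triflate F9 (Tf2O, 2,6-lutidine, CH2Cl2, −78 °C). SN2 displacement by alcohol 5 (2,6-di-tert-butyl-4-methylpyridine, CH2Cl2, rt) inverts the malate carbon and should give the alkoxysuccinate diester F10 with C3 = S. One equivalent of LiOH (THF/H2O, 0 °C) saponifies the more electrophilic ester next to the alkoxy group and gives 16.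

Further compounds
F1 | step 8 | methyl (S)-4-[methoxy(methyl)amino]-4-oxo-3-{[(S)-11-(TBS-oxy)undecan-2-yl]oxy}butanoate | COC(=O)C[C@H](O[C@@H](C)CCCCCCCCCO[Si](C)(C)C(C)(C)C)C(=O)N(C)OC
F2 | step 8 | methyl (S)-4-oxo-3-{[(S)-11-(TBS-oxy)undecan-2-yl]oxy}pentanoate | COC(=O)C[C@H](O[C@@H](C)CCCCCCCCCO[Si](C)(C)C(C)(C)C)C(C)=O
F3 | step 8 | methyl 2-[(2S,5S)-3,5-dimethyl-5-(9-(TBS-oxy)nonyl)-2,5-dihydrofuran-2-yl]acetate | C[C@]1(CCCCCCCCCO[Si](C)(C)C(C)(C)C)C=C(C)[C@H](CC(=O)OC)O1
F4 | step 8 | 2-[(2S,5S)-3,5-dimethyl-5-(9-(TBS-oxy)nonyl)-2,5-dihydrofuran-2-yl]acetic acid | C[C@]1(CCCCCCCCCO[Si](C)(C)C(C)(C)C)C=C(C)[C@H](CC(=O)O)O1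
F5 | step 8 | 5-iodo derivative of 22 (iodine on C5, trans to the lactone oxygen) | C[C@]1(CCCCCCCCCO[Si](C)(C)C(C)(C)C)[C@@H](I)[C@]2(C)OC(=O)C[C@@H]2O1
F6 | step 9 | methyl 2-[(2S,5S)-5-methyl-3-methylidene-5-(9-(TBS-oxy)nonyl)tetrahydrofuran-2-yl]acetate | C[C@]1(CCCCCCCCCO[Si](C)(C)C(C)(C)C)CC(=C)[C@H](CC(=O)OC)O1
F7 | step 9 | 2-[(2S,5S)-5-methyl-3-methylidene-5-(9-(TBS-oxy)nonyl)tetrahydrofuran-2-yl]acetic acid | C[C@]1(CCCCCCCCCO[Si](C)(C)C(C)(C)C)CC(=C)[C@H](CC(=O)O)O1
F8 | step 9 | iodomethyl analogue of 22 (CH2I in place of the C4 methyl group) | C[C@]1(CCCCCCCCCO[Si](C)(C)C(C)(C)C)C[C@]2(CI)OC(=O)C[C@@H]2O1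
F9 | step 5 | dimethyl (R)-2-(trifluoromethylsulfonyloxy)succinate | COC(=O)C[C@@H](OS(=O)(=O)C(F)(F)F)C(=O)OC
F10 | step 5 | dimethyl (S)-2-{[(S)-11-(TBS-oxy)undecan-2-yl]oxy}succinate | COC(=O)C[C@H](O[C@@H](C)CCCCCCCCCO[Si](C)(C)C(C)(C)C)C(=O)OC
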